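The runs were generated by integration for an exercise; the scatter is artificial.

1. Count J against the G lost, not against the clock, and reckon both flasks through that one ratio.

| flask | G | D | temperature | remark | time |
|---|---|---|---|---|---|
| beta | 0.035 M | 0.090 M | −5 °C | run made earlier |  |
| delta | 0.058 M | 0.090 M | 20 °C | run made earlier |  |
| epsilon | 0.093 M | 0.090 M | −5 °C | run made earlier |  |
| oak | 0.10 M | 0.0900 M | 40 °C |  | 20 min |
| cedar | 0.030 M | 0.0900 M | 0 °C |  | 10 min |

| run | time / min | J / % | G / % |
|---|---|---|---|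
| beta | 40.0 | 1.5 | 98.7 |
| beta | 80.0 | 2.9 | 94.6 |
| beta | 120 | 4.7 | 92.3 |
| beta | 150 | 6.2 | 89.3 |
| beta | 180 | 9.4 | 89.2 |
| delta | 5.00 | 2.6 | 96.3 |
| delta | 15.0 | 5.3 | 91.1 |
| delta | 25.0 | 10.7 | 87.6 |
| delta | 40.0 | 11.4 | 79.8 |
| delta | 50.0 | 14.9 | 75.6 |
| epsilon | 15.0 | 1.6 | 98.4 |
| epsilon | 30.0 | 2.2 | 98.4 |
| epsilon | 60.0 | 1.4 | 96.0 |
| epsilon | 90.0 | 2.2 | 94.0 |
| epsilon | 180 | 7.5 | 89.1 |

(scatter of a reading: 1 percentage point)

1. which one finishes higher in amount of J, in percent of the G charged ("neither" within 2 percentage points) (oak / cedar / neither)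
2. amount of J at the end, in percent of the G charged, oak
3. amount of J at the end, in percent of the G charged, cedar

- a reading or a percentage of J counts all its forms, free or not

2. Take the last delta reading, at 50.0 min. Delta lost more G than beta or epsilon, so the scatter weighs least there.

3. Divide the two amounts: J 14.9% over G lost 24.4% gives 0.611. This is the J share, the fraction of the G lost that stands as J (the selectivity for J). An even split between two paths would give 0.5. The reading lies above that, and it carries the scatter. Assume it holds at other temperatures.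

4. Get the G lost. Delta gives 0.00559 min⁻¹, pseudo-first-order with D taken as steady. Assume two doublings up to oak and two halvings down to cedar. Then I reckon oak to lose 36.1% of its G, less than its D charge of 0.900 of the G allows, and cedar to lose 1.39%.

5. Multiply by the share for my own reckoning of J: oak 22.1%, cedar 0.849%.

6. The forecast says oak, with oak 21% (14% to 28%) and cedar 0.8% (0.4% to 1.5%): “J is about 0.65 of the G lost in all three runs”. Its oak value lies below mine, and so does its cedar value.

7. Oak ends at 15.4% J, crystals L counted in, and cedar at 0.786%, so oak finishes higher. Oak converted 26.3% of its G, with D down to 14.8% of its own charge. The J share on that conversion gives 16.1%, and my reckoned G lost for oak stood 9.8 percentage points above that conversion.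

    G + D → J (k = 0.00384 M⁻¹ s⁻¹, Ea = 58.0 kJ mol⁻¹)
    D + J → Q (k = 0.00154 M⁻¹ s⁻¹, Ea = 71.0 kJ mol⁻¹)
    D → X (k = 9.50 × 10⁻⁴ s⁻¹, Ea = 91.0 kJ mol⁻¹)
    L ⇌ J, rate k4*(cs4 - [J]) while solid is left; crystals form when [J] > cs4 (solubility = 5.60 mM, k = 0.00424 s⁻¹)
    G + D → Z (k = 0.00252 M⁻¹ s⁻¹, Ea = 64.0 kJ mol⁻¹)
    D + Z → Q (k = 0.0232 M⁻¹ s⁻¹, Ea = 46.0 kJ mol⁻¹)
    (constants at 40 °C)

8. Take the neighbour of oak with 0.036 M of D, its other charges and its time as in oak. It keeps 89% of its G, so the J share gives 7.02%. The computed flask gives 6.84%.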